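Watch one ratio: how fast the catalyst uses open intermediate, over how fast it makes it, per unit of each.

    reagent + catalyst intermediate → free catalyst + product (k1 = 426 /M/h)
    free catalyst + product ⇌ idle complex (K2 = 33 /M, k2 = 1.30 /M/h)
    free catalyst + open intermediate ⇌ catalyst intermediate (K3 = 25 /M, k3 = 16100 /M/h)
    substrate + free catalyst → free catalyst + open intermediate (k4 = 497 /M/h)

| flask | substrate | reagent | free catalyst | time | remark |
|---|---|---|---|---|---|
| green | 0.097 M (fed, over 16.0 h) | 0.107 M | 0.14 mM | 20 h | a stirred flask in which substrate is dosed at a steady rate over 16.0 h without added volume, worked up at 20 h |
| violet | 0.097 M | 0.107 M | 0.14 mM |  | a single well-mixed tank run continuously and read at steady state, 200 h in it on average |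
| blue | 0.097 M | 0.107 M | 0.14 mM | 20 h | a closed flask charged with all of it at once and left for 20 h |
| teal | 0.097 M | 0.107 M | 0.14 mM |  | one stirred flow tank at steady state, fed with the mixture as stated, mean residence time 20 h |

* the set-up with the highest amount of open intermediate at the outlet or at the end, in percent of the substrate put in ("none" if the first two lie within 2 percentage points) (green / violet / blue / teal / none)
* amount of open intermediate at the outlet or at the end, in percent of the substrate put in, green
* amount of open intermediate at the outlet or at the end, in percent of the substrate put in, violet
* amount of open intermediate at the outlet or at the end, in percent of the substrate put in, blue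
* amount of open intermediate at the outlet or at the end, in percent of the substrate put in, teal

- amounts and yields of product count idle complex too
- the stated concentrations are those of everything mixed, before any reaction; amounts are the same in each set-up
- the feed brings no volume worth counting
- run time (green): 20 h

**First instants.** You start with no open intermediate, and a catalyst must turn 693 times to open the whole charge. At the charged free catalyst, substrate has a half-life of 9.96 h. Open intermediate finds free catalyst far faster than that, with a half-life of 0.31 h by the forward step. But binding is not use. The catalyst intermediate falls back at 644 /h, and it goes on to product at 45.6 /h with the reagent as charged, much more slowly. So 6.61% of bindings count at the start.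

**The ratio.** Multiply the binding constant by that share and divide by the opening constant. This gives the use ratio κ, a selectivity factor: 2.14. Both rates carry c(free catalyst), so it cancels. Losing free catalyst slows the clock, not κ.

**The middle.** Let a be the substrate left and y the open intermediate, both as fractions of the charge. Then y = (a − a^κ)/(κ − 1), and y tops where a = κy. That top is 24.0%. At the charged free catalyst you reach it in 9.59 h. Catalyst held as catalyst intermediate stretches this to about 14.8 h, which is shorter than the 20 h of blue.

**The end.** At that top, on my count, about a quarter of the substrate is product. Reagent has fallen with it, and that lowers κ, so I take my top as a low figure. By the forward rate, free catalyst goes into idle complex with a half-life of 22.0 h at that product level, longer than my 14.8 h. Idle complex takes free catalyst too, so it slows the clock, not κ.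

**My reckoning.** A mixed tank at the same κ tops at 16.5%, less than the closed flask. I commit to blue near 24.0%, the tanks near 16.5%, and green between them, with its substrate arriving over 16.0 h.

**The forecast.** It gives green 23%, violet 16.5%, blue 26%, teal 19%, best blue, with “consumption about twice as fast per unit at the start”. Its blue stands above mine.

**The flask.** The simulation gives green 22.9%, violet 16.3%, blue 26.5% and teal 18.9%, so blue is highest. In blue at 20.0 h, open intermediate is made 1.00 times as fast as it is used, each step taken net, with 70.4% of the reagent left. There κ has become 1.54, and a/κ with 40.8% of the substrate left is 26.5%. Read the same blue flask at 5.00 h: 75.6% of the substrate is left, the curve at κ = 2.14 gives 18.1%, and the flask holds 18.2%.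

(The numbers were set for the occasion; the flask was simulated.)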